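We charge 0.40 M of substrate against 0.52 mM of second catalyst, so each second catalyst must turn over about 769 times for full conversion.

    substrate + free catalyst ⇌ free catalyst + open intermediate (K1 = 0.62, k1 = 42 M⁻¹ min⁻¹)
    second catalyst + open intermediate ⇌ catalyst intermediate (K2 = 4.1 M⁻¹, k2 = 20 M⁻¹ min⁻¹)
    coupling partner + catalyst intermediate → second catalyst + product (k3 = 4.6 M⁻¹ min⁻¹)
    gas ⇌ coupling partner, rate k4*(csat - [coupling partner]) (k4 = 0.076 min⁻¹, csat = 200 mM)

substrate 0.40 M; gas 200 mM (held); free catalyst 2.0 mM; second catalyst 0.52 mM; time 8.0 h

- at the start none of coupling partner is dissolved
- run time (flask): 8.0 h

1. amount of product at 8.0 h, in percent of the substrate charged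
2. concentration of coupling partner in solution at 50 min, in percent of saturation
3. the change that raises the amount of product at 8.0 h, in percent of the substrate charged most ("none" if none brings more than 2 percentage points) (north-west / south-west / west / none)
4. amount of product at 8.0 h, in percent of the substrate charged, after south-west

- north-west: doubling the amount of free catalyst, all else as stated
- south-west: doubling the transfer coefficient of step 4, all else as stated
- west: doubling the saturation concentration of gas, all else as stated

We begin with step 1 at balance, since its relaxation time 4.56 min is much shorter than the run. Open intermediate is then 38.3% of the pool of substrate plus open intermediate. Second catalyst, at 0.52 mM, is scarce beside that pool of 0.40 M, so we hold its two forms in steady state. Catalyst intermediate then takes the share S/(S + Sh) of the second catalyst, where S is the pool and Sh is the pool constant 0.757 M, a Michaelis constant reckoned on the pool. Product forms at the top speed 0.478 mM min⁻¹ times that share. The charged pool gives 0.165 mM min⁻¹, hence 19.8% of the substrate by the end.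

But the pool shrinks as product forms. Taking the mid-run pool instead gives 18.5%.

But the flask also starts with no coupling partner dissolved and no open intermediate. We charge the gas time and the relaxation time as a lost start of 17.7 min, which brings our estimate to 17.8%.

Could transfer still limit the flask after that start? Its capacity 15.2 mM min⁻¹ is much greater than the turnover, so the liquid lags saturation by about 1.09%, and at 50 min we expect 96.7%. South-west shortens the lost start, giving 18.1%. West doubles the top speed while Sh rises less, to 0.878 M, so we choose west.

The forecast gives 17.8% of product, 96.8% at 50 min, west as the best change and 18.2% after south-west, holding that “Gas transfer far outpaces partner consumption”.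

The flask gives 17.9%, 96.8%, west with a gain of 13 percentage points, and 18.2% after south-west. At 8.00 h, catalyst intermediate holds 30.2% of the second catalyst charged, and Sh with the pool left after product gives 30.3%. The neighbour flask with 0.0021 M of second catalyst reaches 57.0% at 8.0 h. Integrating the rate with Sh and that neighbour flask's own top speed, and adding the lost start, puts that conversion at 7.77 h.

The numbers stand for no real mixture; no experiment stands behind them.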